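## Retrosynthetic overview

1. The C8–CH2–C8' bridge is cut last, giving two (2S)-flavans. All aromatic carbons of both come from the symmetric aldehyde 1 (2,6-dihydroxy-4-methoxybenzaldehyde), which with cinnamyl alcohol 2 gives 3 as the only possible regioisomer.
2. The key disconnection in each half is the C2–O1 bond. An enantioselective 6-endo hydroalkoxylation closes the pyran ring of 3 to give 4. C-Methylation of 3 at its last free ring carbon gives 5, which is cyclised the same way to 6.
3. The formyl group marks the bridge position. In 6 it is removed by decarbonylation to give 7, which has one free ring position (C8). In 4 it becomes the bridge carbon (alcohol 8, quinone methide 9).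
4. Order of ring formation: pyran ring of the ring A half (4), pyran ring of the ring B half (6), then union of 9 with 7 to give target 10.

Assumption: aldehyde 1 is bought as a catalogue building block, and the antipode of the chiral acid that delivers the (2S) series is fixed by a pilot run.

IDPi-1 is a BINOL-derived imidodiphosphorimidate Brønsted acid with 3,3'-bis[3,5-bis(trifluoromethyl)phenyl] groups and N-triflyl groups; dppp is 1,3-bis(diphenylphosphino)propane.

## Route

Step 1
Reactants: 1 2,6-dihydroxy-4-methoxybenzaldehyde; 2 (E)-cinnamyl alcohol [(2E)-3-phenylprop-2-en-1-ol]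
Product: 3 2,6-dihydroxy-4-methoxy-3-[(2E)-3-phenylprop-2-en-1-yl]benzaldehyde
Conditions: 1 (2 equiv), BF3·OEt2 (0.3 equiv), 1,4-dioxane, 20 °C
Reagents that add atoms: none
Why: Friedel–Crafts allylation, in which the cinnamyl cation from 2 attacks through its unsubstituted terminus one of the two symmetry-equivalent ring C–H positions of 1 (excess 1 limits double alkylation), so a single regioisomer with the E alkene results and no stereocentre is formed.

Step 2
Reactants: 3 2,6-dihydroxy-4-methoxy-3-[(2E)-3-phenylprop-2-en-1-yl]benzaldehyde
Product: 4 (2S)-7-hydroxy-5-methoxy-2-phenyl-3,4-dihydro-2H-chromene-8-carbaldehyde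
Conditions: IDPi-1 (5 mol %), CHCl3, 4 Å molecular sieves, 40 °C
Reagents that add atoms: none
Why: Proposed new method: the confined strong acid protonates the alkene carbon remote from phenyl while its sulfonylimide site accepts the proton of the neighbouring phenol, so the C2–O1 bond forms by a concerted asynchronous 6-endo addition through a benzylic cation-like transition state inside the chiral pocket, which exposes one alkene face and sets (2S) (the antipode of the acid is chosen accordingly); the closest known reactions are the IDPi-catalysed asymmetric intramolecular hydroalkoxylation of aliphatic alkenols and the racemic triflic-acid cyclisation of 2-cinnamylphenols to flavans, and the formyl group keeps the arene from being protonated or alkylated by the acid.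

Step 3
Reactants: 3 2,6-dihydroxy-4-methoxy-3-[(2E)-3-phenylprop-2-en-1-yl]benzaldehyde
Product: 5 2,6-dihydroxy-4-methoxy-3-methyl-5-[(2E)-3-phenylprop-2-en-1-yl]benzaldehyde
Conditions: NaOMe (2.2 equiv), MeI (1.2 equiv), MeOH, 0 → 20 °C; aq. HCl work-up
Reagents that add atoms: iodomethane, CI
Why: C-methylation of a phloroglucinol-type phenoxide (acylphloroglucinol alkylation), in which the dianion of 3 reacts with iodomethane at its only remaining ring C–H while methanol solvation and chelation to the formyl group hold back O-methylation; no stereocentre is formed.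

Step 4
Reactants: 5 2,6-dihydroxy-4-methoxy-3-methyl-5-[(2E)-3-phenylprop-2-en-1-yl]benzaldehyde
Product: 6 (2S)-7-hydroxy-5-methoxy-6-methyl-2-phenyl-3,4-dihydro-2H-chromene-8-carbaldehyde
Conditions: IDPi-1 (5 mol %), CHCl3, 4 Å molecular sieves, 40 °C
Reagents that add atoms: none
Why: Proposed new method: the same enantioselective 6-endo hydroalkoxylation as in step 2, in which proton transfer to the alkene carbon remote from phenyl and ring closure by the only hydroxyl next to the cinnamyl group occur within the chiral ion pair and set (2S) at the new C–O bond; the closest known reactions are again the IDPi-catalysed hydroalkoxylation of aliphatic alkenols and the racemic acid-catalysed cyclisation of 2-cinnamylphenols.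

Step 5
Reactants: 6 (2S)-7-hydroxy-5-methoxy-6-methyl-2-phenyl-3,4-dihydro-2H-chromene-8-carbaldehyde
Product: 7 (2S)-5-methoxy-6-methyl-2-phenyl-3,4-dihydro-2H-chromen-7-ol
Conditions: [Rh(dppp)2]Cl (5 mol %), diglyme, 160 °C, N2 stream
Reagents that add atoms: none
Why: Tsuji–Wilkinson-type catalytic decarbonylation, in which oxidative addition of the formyl C–H bond to monovalent rhodium, CO de-insertion and C–H reductive elimination replace CHO by H and leave C8 as the only free ring position; C2 is not touched.

Step 6
Reactants: 4 (2S)-7-hydroxy-5-methoxy-2-phenyl-3,4-dihydro-2H-chromene-8-carbaldehyde; 7 (2S)-5-methoxy-6-methyl-2-phenyl-3,4-dihydro-2H-chromen-7-ol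
Product: 10 (2S)-8-{[(2S)-7-hydroxy-5-methoxy-6-methyl-2-phenyl-3,4-dihydro-2H-chromen-8-yl]methyl}-5-methoxy-2-phenyl-3,4-dihydro-2H-chromen-7-ol, via benzylic alcohol 8 (not isolated), via o-quinone methide 9 (not isolated)
Conditions: 4, NaBH4 (1.2 equiv), THF–MeOH 4:1, 0 °C; then 7 (2 equiv), HCl (4 M in dioxane, to pH 1), 0 → 20 °C
Reagents that add atoms: none
Why: Borohydride reduction of the salicylaldehyde, acid-induced loss of water to the o-quinone methide and Friedel–Crafts (Michael-type) attack by the only free aromatic carbon of 7 form the methylene bridge with fixed regiochemistry, the excess of 7 suppresses self-condensation of 9 at C6 of ring A, both stereocentres are remote and untouched, and any (2R) contaminant ends up in a separable diastereomer.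

## Compound list

1 | 2,6-dihydroxy-4-methoxybenzaldehyde | COc1cc(O)c(C=O)c(O)c1 | starting material
2 | (E)-cinnamyl alcohol, (2E)-3-phenylprop-2-en-1-ol | OC/C=C/c1ccccc1 | starting material
3 | 2,6-dihydroxy-4-methoxy-3-[(2E)-3-phenylprop-2-en-1-yl]benzaldehyde | COc1cc(O)c(C=O)c(O)c1C/C=C/c1ccccc1 | intermediate
4 | (2S)-7-hydroxy-5-methoxy-2-phenyl-3,4-dihydro-2H-chromene-8-carbaldehyde | COc1cc(O)c(C=O)c2c1CC[C@@H](c1ccccc1)O2 | intermediate
5 | 2,6-dihydroxy-4-methoxy-3-methyl-5-[(2E)-3-phenylprop-2-en-1-yl]benzaldehyde | COc1c(C)c(O)c(C=O)c(O)c1C/C=C/c1ccccc1 | intermediate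
6 | (2S)-7-hydroxy-5-methoxy-6-methyl-2-phenyl-3,4-dihydro-2H-chromene-8-carbaldehyde | COc1c(C)c(O)c(C=O)c2c1CC[C@@H](c1ccccc1)O2 | intermediate
7 | (2S)-5-methoxy-6-methyl-2-phenyl-3,4-dihydro-2H-chromen-7-ol | COc1c(C)c(O)cc2c1CC[C@@H](c1ccccc1)O2 | intermediate
8 | (2S)-8-(hydroxymethyl)-5-methoxy-2-phenyl-3,4-dihydro-2H-chromen-7-ol (not isolated) | COc1cc(O)c(CO)c2c1CC[C@@H](c1ccccc1)O2 | intermediate
9 | (2S)-5-methoxy-8-methylidene-2-phenyl-3,4-dihydro-2H-chromen-7(8H)-one (not isolated) | COC1=CC(=O)C(=C)C2=C1CC[C@@H](c1ccccc1)O2 | intermediate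
10 | (2S)-8-{[(2S)-7-hydroxy-5-methoxy-6-methyl-2-phenyl-3,4-dihydro-2H-chromen-8-yl]methyl}-5-methoxy-2-phenyl-3,4-dihydro-2H-chromen-7-ol | COc1cc(O)c(Cc2c(O)c(C)c(OC)c3c2O[C@H](c2ccccc2)CC3)c2c1CC[C@@H](c1ccccc1)O2 | target

## Step count and risks

Total steps: 6. Longest linear sequence: 5 (steps 1, 3, 4, 5 and 6; step 2 is the short branch).

**Steps 2 and 4 (the proposed hydroalkoxylation, one transformation used twice).** The chelated, weakly nucleophilic phenol may react slowly, the formyl oxygen may bind the acid, and the enantioselectivity is untested on this substrate class. The fallback uses known chemistry and sets out from 3 (and, for step 4, from 5). The phenol is cyclised with CF3SO3H (5 mol %) in toluene at 60 °C, the known racemic acid-catalysed hydroalkoxylation of 2-cinnamylphenols. The enantiomers are then separated by preparative chromatography on a cellulose tris(3,5-dimethylphenylcarbamate) phase. From 3 this gives 4 together with its mirror image (2R)-7-hydroxy-5-methoxy-2-phenyl-3,4-dihydro-2H-chromene-8-carbaldehyde F1, which is discarded. From 5 it gives 6 together with (2R)-7-hydroxy-5-methoxy-6-methyl-2-phenyl-3,4-dihydro-2H-chromene-8-carbaldehyde F2. The route is rejoined at 4 and at 6.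

**Step 3 (C-methylation).** O-Methylation or dearomatising alkylation at the cinnamyl-bearing carbon may compete. The fallback brings the methyl group in with the arene and sets out from 2 and purchased 2-methylbenzene-1,3,5-triol F3. Vilsmeier–Haack formylation (POCl3, DMF, then water) at one of its two equivalent ring positions gives 2,4,6-trihydroxy-3-methylbenzaldehyde F4. O-Methylation of the hydroxyl para to the formyl group, the most acidic one and remote from the formyl chelate (MeI 1.0 equiv, K2CO3, acetone), gives 2,6-dihydroxy-4-methoxy-3-methylbenzaldehyde F5. Cinnamylation of its single free ring carbon with 2 under the conditions of step 1 rejoins the route at 5.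

**Step 5 (decarbonylation).** The aldehyde is flanked by two oxygen substituents, and the ortho hydroxyl can hold rhodium as a stable acyl hydride chelate. The fallback sets out from 6. Oxidation of the aldehyde (NaClO2, NaH2PO4, 2-methylbut-2-ene, t-BuOH–H2O) gives (2S)-7-hydroxy-5-methoxy-6-methyl-2-phenyl-3,4-dihydro-2H-chromene-8-carboxylic acid F6. This 2-hydroxy-4,6-dialkoxybenzoic acid undergoes protodecarboxylation on warming (DMSO, 110 °C) and rejoins the route at 7.

## Further compounds

F1 | step 2 | (2R)-7-hydroxy-5-methoxy-2-phenyl-3,4-dihydro-2H-chromene-8-carbaldehyde | COc1cc(O)c(C=O)c2c1CC[C@H](c1ccccc1)O2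
F2 | step 4 | (2R)-7-hydroxy-5-methoxy-6-methyl-2-phenyl-3,4-dihydro-2H-chromene-8-carbaldehyde | COc1c(C)c(O)c(C=O)c2c1CC[C@H](c1ccccc1)O2
F3 | step 3 | 2-methylbenzene-1,3,5-triol (purchased) | Cc1c(O)cc(O)cc1O
F4 | step 3 | 2,4,6-trihydroxy-3-methylbenzaldehyde | Cc1c(O)cc(O)c(C=O)c1O
F5 | step 3 | 2,6-dihydroxy-4-methoxy-3-methylbenzaldehyde | COc1cc(O)c(C=O)c(O)c1C
F6 | step 5 | (2S)-7-hydroxy-5-methoxy-6-methyl-2-phenyl-3,4-dihydro-2H-chromene-8-carboxylic acid | COc1c(C)c(O)c(C(=O)O)c2c1CC[C@@H](c1ccccc1)O2
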